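(The numbers in the tables are calculated for substances that don't exist, noise included.)

A closed, stirred vessel holds 0.50 M substrate and 0.750 M reagent at constant temperature. The flasks differ in the free catalyst charged, and each is read at 15 h.

| flask | substrate | reagent | free catalyst | remark | time |
|---|---|---|---|---|---|
| spring | 0.50 M | 0.75 M | 1.8 mM | run made earlier |  |
| midnight | 0.50 M | 0.75 M | 17 mM | run made earlier |  |
| theta | 0.50 M | 0.750 M | 5.0 mM |  | 15 h |
| gamma | 0.50 M | 0.750 M | 15 mM |  | 15 h |
| epsilon | 0.50 M | 0.750 M | 8.0 mM |  | 15 h |
| delta | 0.50 M | 0.750 M | 1.2 mM |  | 15 h |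
| beta | 0.50 M | 0.750 M | 2.5 mM |  | 15 h |

| run | time / h | target / % |
|---|---|---|
| spring | 0.833 | 1.0 |
| spring | 1.33 | 1.7 |
| spring | 2.00 | 2.0 |
| spring | 3.00 | 3.5 |
| spring | 5.00 | 4.3 |
| spring | 6.00 | 5.5 |
| spring | 10.0 | 8.8 |
| midnight | 0.500 | 3.8 |
| midnight | 1.50 | 11.0 |
| midnight | 3.00 | 20.3 |
| midnight | 5.00 | 29.3 |
| midnight | 6.00 | 33.1 |
| midnight | 8.00 | 39.3 |
| midnight | 10.0 | 45.1 |

(each reading ± 0.5 percentage points)

- all flasks from highest to lowest amount of target, in percent of the substrate charged, at 15 h (theta / gamma / epsilon / delta / beta)
- the amount of target, in percent of the substrate charged of the flask you put first, at 15 h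
- the amount of target, in percent of the substrate charged of the flask you put last, at 15 h



If the rate scales with the catalyst charge, a larger charge reaches a given conversion in proportionally fewer hours. So I measure each flask on a normalised time axis. The catalyst-time of gamma, 225 mM·h, is its charge multiplied by its hours. My rule is that flasks with equal substrate and reagent charges and equal catalyst-time should hold about equal target.

The two runs test this. Spring at 10.0 h has a catalyst-time of 18.0 mM·h and reads 8.8 %. A straight line between midnight's first two readings gives 7.82 % at that catalyst-time. The gap of 0.98 percentage points stands against a scatter of 0.5 points, so at that catalyst-time I trust the rule to about that gap.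

Delta has a catalyst-time of 18.0 mM·h, equal to that of spring at its last reading, so my value for delta is that reading, 8.8 %. Gamma corresponds to midnight at 13.2 h, later than its last reading. The line through midnight's last two readings gives 54.5 %. I take that as a high estimate, since midnight gains less per hour late than early. At one common time, catalyst-time ranks as the charge, so gamma has the largest and delta the smallest, and I expect target to rank the same way.

The forecast gives gamma > epsilon > theta > beta > delta, with 52 % first and 9.2 % last, and of the first it says "Gamma at 15 h then corresponds to midnight at about 13 h". Its top lies 2.5 points below my high estimate, and its low stands 0.4 points above my value for delta.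

The simulation gives gamma > epsilon > theta > beta > delta, with gamma at 52.0 % and delta at 8.78 %.

    2 catalyst intermediate C → spent catalyst (k = 23.0 M⁻¹ h⁻¹)
    reagent + catalyst intermediate A → catalyst intermediate B (k = 130 M⁻¹ h⁻¹)
    catalyst intermediate C → free catalyst + target (k = 4.80 h⁻¹)
    catalyst intermediate B → by-product + catalyst intermediate C (k = 16.0 h⁻¹)
    substrate + free catalyst ⇌ catalyst intermediate A (K = 2.20 M⁻¹, k = 31.0 M⁻¹ h⁻¹)

The same reckoning serves gamma read earlier, at 4.0 h. Its catalyst-time is 60.0 mM·h, which corresponds to midnight at 3.53 h, between the readings at 3.00 h and 5.00 h. The straight line there gives 22.7 %, and the flask holds 22.8 %. Catalyst-time counts the charge, whereas in gamma at that moment free catalyst is 14.4 % of the catalyst charged and spent catalyst 45.4 %.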